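**Retrosynthetic overview**
1. Last operation, rings C then A in one flask: an open chain gives the whole chromanone. O1–C8a forms by cyclodehydration of an (S)-δ-hydroxy-β-diketone. C4a–C5 then forms by ketene C-acylation/6π closure of a dioxinone-masked β-keto acid.
2. The 8-prenyl group sits on the chain carbon between the future C7 and C8a carbonyls. Closing ring C first therefore fixes 8- over 6-prenyl. C2 is carried in as a preformed carbinol.
3. Open chain ⇒ C4–C4a Claisen disconnection: dianion of a prenylated keto-dioxinone plus an (S)-β-hydroxy ester.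
4. (S)-β-hydroxy ester ⇒ catalytic asymmetric acetate aldol on 4-methoxy-3-prenylbenzaldehyde ⇒ Suzuki prenylation of 3-bromo-4-methoxybenzaldehyde (ring B is bought).
5. Prenylated keto-dioxinone ⇒ γ-acetylation, then C-prenylation of the diketene–acetone adduct.

Assumption: the target is the (2S)-flavanone. Compounds 12–16 are drawn as keto tautomers, and their CH(prenyl) centre is labile, left undefined, and lost on aromatisation.

**Step 1**
Reactants: 1 3-bromo-4-methoxybenzaldehyde; 2 3-methylbut-2-enylboronic acid pinacol ester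
Product: 3 4-methoxy-3-(3-methylbut-2-en-1-yl)benzaldehyde
Conditions: Pd-PEPPSI-IPent (2 mol %), 5 M aq KOH, THF, 70 °C
Reagents that add atoms: none
Why: Suzuki–Miyaura allyl–aryl coupling in which the very bulky NHC ligand forces reductive elimination from the less hindered σ-prenyl-Pd isomer, giving the linear (α) prenyl arene, while the non-enolisable electron-rich aldehyde tolerates the biphasic base.

**Step 2**
Reactants: 3 4-methoxy-3-(3-methylbut-2-en-1-yl)benzaldehyde; 4 1-(tert-butyldimethylsilyloxy)-1-methoxyethene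
Product: 6 methyl (3S)-3-hydroxy-3-[4-methoxy-3-(3-methylbut-2-en-1-yl)phenyl]propanoate, via trichlorosilyl aldolate 5 (not isolated)
Conditions: SiCl4 (1.1 equiv), binaphthyldiamine-derived bisphosphoramide (5 mol %), i-Pr2NEt (10 mol %), CH2Cl2, −78 °C; sat. aq NaHCO3
Reagents that add atoms: none
Why: Lewis-base-activated SiCl4 Mukaiyama acetate aldol in which the aldehyde sits in the chiral bisphosphoramide·SiCl3+ pocket and the catalyst antipode that leaves the Si face open is used, so C–C bond formation sets the carbinol (future C2) as (S), while the catalytic amine scavenges HCl and protects the prenyl group.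

**Step 3**
Reactants: 7 2,2,6-trimethyl-4H-1,3-dioxin-4-one; 8 acetyl chloride
Product: 10 2,2-dimethyl-6-(2-oxopropyl)-4H-1,3-dioxin-4-one, via lithium dienolate 9 (not isolated)
Conditions: 7 (2 equiv), LiHMDS (2 equiv), THF, −78 °C; 8 (1 equiv), −78 → −20 °C; 1 M HCl
Reagents that add atoms: none
Why: Vinylogous Claisen condensation (γ-C-acylation of the dioxinone lithium dienolate by an acid chloride), with the second equivalent of dienolate deprotonating the more acidic product and so preventing double acylation.

**Step 4**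
Reactants: 10 2,2-dimethyl-6-(2-oxopropyl)-4H-1,3-dioxin-4-one; 11 1-bromo-3-methylbut-2-ene
Product: 12 2,2-dimethyl-6-(6-methyl-2-oxohept-5-en-3-yl)-4H-1,3-dioxin-4-one
Conditions: K2CO3 (1.1 equiv), acetone, 23 °C
Reagents that add atoms: none
Why: SN2 C-alkylation of a soft, doubly activated enolate (ketone plus vinylogous ester) with an allylic bromide, which places the future C8 prenyl group on the chain and creates only a labile centre that disappears later.

**Step 5**
Reactants: 12 2,2-dimethyl-6-(6-methyl-2-oxohept-5-en-3-yl)-4H-1,3-dioxin-4-one; 6 methyl (3S)-3-hydroxy-3-[4-methoxy-3-(3-methylbut-2-en-1-yl)phenyl]propanoate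
Product: 14 6-{(10S)-10-hydroxy-10-[4-methoxy-3-(3-methylbut-2-en-1-yl)phenyl]-2-methyl-6,8-dioxodec-2-en-5-yl}-2,2-dimethyl-4H-1,3-dioxin-4-one, via dilithio dianion 13 (not isolated)
Conditions: 12 (3 equiv, excess recovered), LDA (6.1 equiv), THF, −78 °C, 1 h; 6 (1 equiv), −78 → −30 °C; AcOH at −78 °C, pH 5 buffer
Reagents that add atoms: none
Why: Claisen condensation of a 1,3-dicarbonyl dianion (Hauser–Harris reactivity, the last-formed terminal carbanion being the nucleophile) with an unprotected β-hydroxy ester, as in the industrial δ-hydroxy-β-keto ester synthesis where the first equivalent of base only makes the alkoxide, and since no bond to the carbinol carbon is touched (S) is retained.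

**Step 6**
Reactants: 14 6-{(10S)-10-hydroxy-10-[4-methoxy-3-(3-methylbut-2-en-1-yl)phenyl]-2-methyl-6,8-dioxodec-2-en-5-yl}-2,2-dimethyl-4H-1,3-dioxin-4-one
Product: 17 (2S)-5,7-dihydroxy-2-[4-methoxy-3-(3-methylbut-2-en-1-yl)phenyl]-8-(3-methylbut-2-en-1-yl)-2,3-dihydro-4H-chromen-4-one, via dihydropyranone-dioxinone 15 (not isolated), via acylketene 16 (not isolated)
Conditions: PPTS (20 mol %), 4 Å MS, PhMe (5 mM), 60 °C, 3 h; then same flask, 110 °C, 1 h
Reagents that add atoms: none
Why: Proposed new method: mild acid first closes the carbinol oxygen onto the δ-carbonyl (known cyclodehydration of δ-hydroxy-β-diketones to 2,3-dihydro-4-pyranones, C–O bond at the stereocentre untouched so (S) is kept), which ties up the only enol oxygen that could give a 2-pyrone, makes the resorcylate-type aldol geometrically impossible and bonds O1 next to the prenyl-bearing carbon so that only the 8-prenyl isomer can form; at 110 °C retro-[4+2] loss of acetone gives acylketene 16, whose enol is a dienylketene that closes at the nucleophilic α-carbon of the vinylogous ester (C-acylation/6π-electrocyclisation) and tautomerises to the phloroglucinol ring under neutral conditions that do not open the flavanone; the closest known reaction types are dioxinone thermolysis–ketene trapping–aromatisation to resorcylates, the dienylketene closure that ends the Danheiser benzannulation, and the biomimetic Claisen-type cyclisation of 3,5,7-triketo esters to acylphloroglucinols.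

**Compound list**
1 | 3-bromo-4-methoxybenzaldehyde | COc1ccc(C=O)cc1Br | starting material
2 | 3-methylbut-2-enylboronic acid pinacol ester | CC(C)=CCB1OC(C)(C)C(C)(C)O1 | starting material
3 | 4-methoxy-3-(3-methylbut-2-en-1-yl)benzaldehyde | COc1ccc(C=O)cc1CC=C(C)C | intermediate
4 | 1-(tert-butyldimethylsilyloxy)-1-methoxyethene | C=C(OC)O[Si](C)(C)C(C)(C)C | starting material
5 | methyl (3S)-3-[4-methoxy-3-(3-methylbut-2-en-1-yl)phenyl]-3-(trichlorosilyloxy)propanoate | COC(=O)C[C@H](O[Si](Cl)(Cl)Cl)c1ccc(OC)c(CC=C(C)C)c1 | intermediate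
6 | methyl (3S)-3-hydroxy-3-[4-methoxy-3-(3-methylbut-2-en-1-yl)phenyl]propanoate | COC(=O)C[C@H](O)c1ccc(OC)c(CC=C(C)C)c1 | intermediate
7 | 2,2,6-trimethyl-4H-1,3-dioxin-4-one | CC1=CC(=O)OC(C)(C)O1 | starting material
8 | acetyl chloride | CC(=O)Cl | starting material
9 | lithium 2,2-dimethyl-6-methylidene-6H-1,3-dioxin-4-olate | [Li+].C=C1C=C([O-])OC(C)(C)O1 | intermediate
10 | 2,2-dimethyl-6-(2-oxopropyl)-4H-1,3-dioxin-4-one | CC(=O)CC1=CC(=O)OC(C)(C)O1 | intermediate
11 | 1-bromo-3-methylbut-2-ene (prenyl bromide) | CC(C)=CCBr | starting material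
12 | 2,2-dimethyl-6-(6-methyl-2-oxohept-5-en-3-yl)-4H-1,3-dioxin-4-one | CC(=O)C(CC=C(C)C)C1=CC(=O)OC(C)(C)O1 | intermediate
13 | dilithio dianion of 12 (deprotonated at the methine and at the terminal methyl) | [Li+].[Li+].C=C([O-])C(CC=C(C)C)=C1C=C([O-])OC(C)(C)O1 | intermediate
14 | 6-{(10S)-10-hydroxy-10-[4-methoxy-3-(3-methylbut-2-en-1-yl)phenyl]-2-methyl-6,8-dioxodec-2-en-5-yl}-2,2-dimethyl-4H-1,3-dioxin-4-one | COc1ccc([C@@H](O)CC(=O)CC(=O)C(CC=C(C)C)C2=CC(=O)OC(C)(C)O2)cc1CC=C(C)C | intermediate
15 | 6-{1-[(2S)-2-[4-methoxy-3-(3-methylbut-2-en-1-yl)phenyl]-4-oxo-3,4-dihydro-2H-pyran-6-yl]-4-methylpent-3-en-1-yl}-2,2-dimethyl-4H-1,3-dioxin-4-one | COc1ccc([C@@H]2CC(=O)C=C(C(CC=C(C)C)C3=CC(=O)OC(C)(C)O3)O2)cc1CC=C(C)C | intermediate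
16 | 4-[(2S)-2-[4-methoxy-3-(3-methylbut-2-en-1-yl)phenyl]-4-oxo-3,4-dihydro-2H-pyran-6-yl]-7-methylocta-1,6-diene-1,3-dione (acylketene) | COc1ccc([C@@H]2CC(=O)C=C(C(CC=C(C)C)C(=O)C=C=O)O2)cc1CC=C(C)C | intermediate
17 | (2S)-5,7-dihydroxy-2-[4-methoxy-3-(3-methylbut-2-en-1-yl)phenyl]-8-(3-methylbut-2-en-1-yl)-2,3-dihydro-4H-chromen-4-one | COc1ccc([C@@H]2CC(=O)c3c(O)cc(O)c(CC=C(C)C)c3O2)cc1CC=C(C)C | target

**Total step count:** 6. **Longest linear sequence:** 4 (1 → 3 → 6 → 14 → 17, and equally 7 → 10 → 12 → 14 → 17).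

**Three steps most likely to fail**

Step 6 carries the most risk. Ketene 16 may dimerise or be hydrolysed instead of closing on carbon, and acid may cyclise the 8-prenyl group onto the 7-OH. The fallback sets out from 14 and comes back at 17, replacing the neutral pericyclic closure by an anionic one. Only the 60 °C acid stage is run and dihydropyranone 15 is isolated. Compound 15 is then heated in toluene with methanol, so that ketene 16 is intercepted as methyl 4-[(2S)-2-aryl-4-oxo-3,4-dihydro-2H-pyran-6-yl]-7-methyl-3-oxooct-6-enoate F1. Ring A is closed by a vinylogous Dieckmann (biomimetic Claisen-type) cyclisation with Mg(OMe)2 in MeOH at 0–23 °C. Contact time is kept short to limit retro-oxa-Michael racemisation.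

Step 5 may fail because the alkoxide-bearing ester is a poor electrophile, or because enolisation of 6 outruns acylation. The fallback sets out from 6 and comes back at 14, changing both the acyl donor and the protecting-group tactic. Compound 6 is converted with MeNHOMe·HCl/i-PrMgCl into the (S)-β-hydroxy Weinreb amide F2. This is silylated with TBSCl/imidazole to the TBS ether F3. F3 is added to only 1.1 equiv of dianion 13, where the chelated tetrahedral adduct survives until the quench, so no excess of 12 is consumed. The product is the TBS-protected diketo-dioxinone F4, and pyridine-buffered HF·pyridine in THF at 0 °C releases 14.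

Step 2 may give insufficient ee, the wrong sense of induction, or prenyl damage by chlorosilane/HCl. The fallback sets out from 3 and comes back at 6, setting the centre by reduction instead of C–C bond formation. Roskamp homologation of 3 with methyl diazoacetate (NbCl5 or SnCl2 catalyst, CH2Cl2) gives methyl 3-[4-methoxy-3-(3-methylbut-2-en-1-yl)phenyl]-3-oxopropanoate F5. Noyori–Ikariya transfer hydrogenation with RuCl[(S,S)-TsDPEN](p-cymene) in HCO2H/Et3N reduces the aryl ketone to the (S)-carbinol 6. The sense of induction follows the established aryl-ketone rule, and the prenyl alkene is not reduced.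

**Further compounds**
F1 | step 6 | methyl 4-[(2S)-2-[4-methoxy-3-(3-methylbut-2-en-1-yl)phenyl]-4-oxo-3,4-dihydro-2H-pyran-6-yl]-7-methyl-3-oxooct-6-enoate | COc1ccc([C@@H]2CC(=O)C=C(C(CC=C(C)C)C(=O)CC(=O)OC)O2)cc1CC=C(C)C
F2 | step 5 | (3S)-3-hydroxy-N-methoxy-3-[4-methoxy-3-(3-methylbut-2-en-1-yl)phenyl]-N-methylpropanamide | CON(C)C(=O)C[C@H](O)c1ccc(OC)c(CC=C(C)C)c1
F3 | step 5 | (3S)-3-(tert-butyldimethylsilyloxy)-N-methoxy-3-[4-methoxy-3-(3-methylbut-2-en-1-yl)phenyl]-N-methylpropanamide | CON(C)C(=O)C[C@H](O[Si](C)(C)C(C)(C)C)c1ccc(OC)c(CC=C(C)C)c1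
F4 | step 5 | O-TBS ether of 14 | COc1ccc([C@@H](O[Si](C)(C)C(C)(C)C)CC(=O)CC(=O)C(CC=C(C)C)C2=CC(=O)OC(C)(C)O2)cc1CC=C(C)C
F5 | step 2 | methyl 3-[4-methoxy-3-(3-methylbut-2-en-1-yl)phenyl]-3-oxopropanoate | COC(=O)CC(=O)c1ccc(OC)c(CC=C(C)C)c1
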